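**Retrosynthetic overview**

1. Drimane numbering is used: decalin C1–C10, gem-dimethyl on C4, CH3 on C10, C11 = carboxyl carbon on C9, C12 = formyl carbon on C8; β = face of the C10 methyl; TBS = tert-butyldimethylsilyl, TBDPS = tert-butyldiphenylsilyl. The route rests on one feature: rings A and B share the C5–C10 bond and ring B carries C8–C9 directly beside it, so cutting C5–C10 and C8–C9 unfolds the whole decalin into a 1,7,9-decatriene (dienophile C9=C10 with C11 as the activating acyl group, diene C5=C6–C7=C8 with the C6 oxygen as a 2-silyloxy group, tether C1–C4).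
2. Ring order: no ring exists before the key step; an auxiliary-controlled intramolecular Diels–Alder reaction of the (E)-enoyl (S)-4-benzyloxazolidinone imide closes ring A and ring B together.
3. After the cycloaddition: imide → tert-butyl ester; 9α-OH by oxidation of the C9 ester enolate before the enone exists; C6 enol silane → 7-en-6-one → 6β-ol → trienoate; C12 silyl ether → aldehyde; ester → acid.
4. Before it: triene ← enone imide (enol silylation) ← enone acid + auxiliary; C6–C7 by Weinreb ketone synthesis with an (E)-alkenyllithium; C1–C10 by B-alkyl Suzuki coupling with an (E)-enol triflate; C3–C4 by conjugate allylation of an isopropylidene malonate.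

Key step: step 12

Assumption: the target is taken in the open 11-carboxylic acid/12-aldehyde form as drawn (ring–chain tautomerism to a 12-hydroxy-11,12-olide is not considered), and (2E,4E,6E)-octa-2,4,6-trienoic acid and diethyl isopropylidenemalonate are taken as purchasable.

**Route**

Step 1
Reactants: 1 diethyl 2-(propan-2-ylidene)propanedioate (diethyl isopropylidenemalonate); 2 allylmagnesium bromide
Product: 3 diethyl 2-(2-methylpent-4-en-2-yl)propanedioate
Conditions: CuI (10 mol %), THF, −20 → 0 °C; then 1 M HCl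
Reagents that add atoms: none
Why: Copper-catalysed conjugate addition of the allyl Grignard reagent to the doubly activated alkylidene malonate should create the quaternary C4 with its gem-dimethyl pair without competing 1,2-addition; no stereocentre is formed.

Step 2
Reactants: 3 diethyl 2-(2-methylpent-4-en-2-yl)propanedioate
Product: 4 ethyl 3,3-dimethylhex-5-enoate
Conditions: LiCl, H2O, DMSO, 160 °C
Reagents that add atoms: none
Why: Krapcho dealkoxycarbonylation of the monosubstituted malonate should remove one ester group and leave the ethyl ester (C5–C6), the terminal alkene being inert.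

Step 3
Reactants: 4 ethyl 3,3-dimethylhex-5-enoate
Product: 5 N-methoxy-N,3,3-trimethylhex-5-enamide
Conditions: MeNH(OMe)·HCl, i-PrMgCl, THF, −20 → 0 °C; then 1 M HCl
Reagents that add atoms: N,O-dimethylhydroxylamine hydrochloride, CNOC.Cl
Why: Aminolysis of the ester by the chloromagnesium amide of N,O-dimethylhydroxylamine (Weinreb amide formation) should give the acyl donor needed for a clean ketone synthesis at C6.

Step 4
Reactants: 6 tert-butyl 3-oxobutanoate
Product: 8 tert-butyl (2E)-3-{[(trifluoromethyl)sulfonyl]oxy}but-2-enoate, via tetramethylammonium enolate 7 (not isolated)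
Conditions: aq Me4NOH, toluene, 5 °C; then Tf2O
Reagents that add atoms: trifluoromethanesulfonic anhydride, O=S(=O)(OS(=O)(=O)C(F)(F)F)C(F)(F)F
Why: O-Triflation of the non-chelated ammonium enolate (stereoselective enol triflation of a β-keto ester) should give the (E)-enol triflate, with the leaving group trans to the ester so that the incoming C1 chain will sit trans to C11.

Step 5
Reactants: 5 N-methoxy-N,3,3-trimethylhex-5-enamide; 8 tert-butyl (2E)-3-{[(trifluoromethyl)sulfonyl]oxy}but-2-enoate
Product: 10 tert-butyl (2E)-9-[methoxy(methyl)amino]-3,7,7-trimethyl-9-oxonon-2-enoate, via alkylborane 9 (not isolated)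
Conditions: 9-BBN, THF, rt; then 8, Pd(dppf)Cl2 (5 mol %), 3 M aq K3PO4, DMF, rt → 50 °C
Reagents that add atoms: none
Why: Anti-Markovnikov hydroboration of the terminal alkene with 9-BBN followed by B-alkyl Suzuki–Miyaura coupling with the enol triflate should forge C1–C10 with retention of the (E)-alkene geometry, the Weinreb amide and the tert-butyl ester being tolerated.

Step 6
Reactants: 11 prop-2-yn-1-ol
Product: 12 tert-butyl(diphenyl)(prop-2-yn-1-yloxy)silane
Conditions: TBDPSCl, imidazole, CH2Cl2, 0 °C → rt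
Reagents that add atoms: tert-butyl(chloro)diphenylsilane, CC(C)(C)[Si](Cl)(c1ccccc1)c1ccccc1
Why: Standard silylation of the primary alcohol gives an acid-tolerant TBDPS ether that should survive the later tert-butyl ester cleavage.

Step 7
Reactants: 12 tert-butyl(diphenyl)(prop-2-yn-1-yloxy)silane
Product: 14 tert-butyl{[(2E)-3-iodoprop-2-en-1-yl]oxy}diphenylsilane, via alkenylzirconocene chloride 13 (not isolated)
Conditions: Cp2Zr(H)Cl, THF, rt; then I2, 0 °C
Reagents that add atoms: iodine, II
Why: syn-Hydrozirconation places zirconium on the terminal carbon and iodinolysis proceeds with retention, so the (E)-alkenyl iodide (future C7=C8 geometry) should result.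

Step 8
Reactants: 14 tert-butyl{[(2E)-3-iodoprop-2-en-1-yl]oxy}diphenylsilane; 10 tert-butyl (2E)-9-[methoxy(methyl)amino]-3,7,7-trimethyl-9-oxonon-2-enoate
Product: 16 tert-butyl (2E,10E)-12-{[tert-butyl(diphenyl)silyl]oxy}-3,7,7-trimethyl-9-oxododeca-2,10-dienoate, via alkenyllithium 15 (not isolated)
Conditions: t-BuLi (2.0 equiv), Et2O, −78 °C; then 10, THF, −78 °C; cold 0.5 M HCl
Reagents that add atoms: none
Why: Iodine–lithium exchange with retention of geometry and addition of the alkenyllithium to the Weinreb amide (Weinreb ketone synthesis) should give the (E)-enone through a stable chelate, the hindered conjugated tert-butyl ester being untouched at −78 °C.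

Step 9
Reactants: 16 tert-butyl (2E,10E)-12-{[tert-butyl(diphenyl)silyl]oxy}-3,7,7-trimethyl-9-oxododeca-2,10-dienoate
Product: 17 (2E,10E)-12-{[tert-butyl(diphenyl)silyl]oxy}-3,7,7-trimethyl-9-oxododeca-2,10-dienoic acid
Conditions: TFA/CH2Cl2 (1:4), 0 °C → rt
Reagents that add atoms: none
Why: Acidolysis of the tert-butyl ester with loss of isobutene should unmask the C11 acid without touching the enone or the TBDPS ether.

Step 10
Reactants: 17 (2E,10E)-12-{[tert-butyl(diphenyl)silyl]oxy}-3,7,7-trimethyl-9-oxododeca-2,10-dienoic acid; 18 (4S)-4-benzyl-1,3-oxazolidin-2-one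
Product: 20 (4S)-4-benzyl-3-[(2E,10E)-12-{[tert-butyl(diphenyl)silyl]oxy}-3,7,7-trimethyl-9-oxododeca-2,10-dienoyl]-1,3-oxazolidin-2-one, via mixed pivalic anhydride 19 (not isolated)
Conditions: t-BuCOCl, Et3N, THF, −20 °C; then 18, LiCl, rt
Reagents that add atoms: none
Why: N-Acylation of the oxazolidinone through the mixed pivalic anhydride under LiCl/Et3N avoids strong base and should attach the auxiliary at C11 without isomerising the (E)-enoyl unit.

Step 11
Reactants: 20 (4S)-4-benzyl-3-[(2E,10E)-12-{[tert-butyl(diphenyl)silyl]oxy}-3,7,7-trimethyl-9-oxododeca-2,10-dienoyl]-1,3-oxazolidin-2-one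
Product: 21 (4S)-4-benzyl-3-[(2E,8Z,10E)-9-{[tert-butyl(dimethyl)silyl]oxy}-12-{[tert-butyl(diphenyl)silyl]oxy}-3,7,7-trimethyldodeca-2,8,10-trienoyl]-1,3-oxazolidin-2-one
Conditions: TBSOTf, Et3N, CH2Cl2, −78 → 0 °C
Reagents that add atoms: tert-butyldimethylsilyl trifluoromethanesulfonate, CC(C)(C)[Si](C)(C)OS(=O)(=O)C(F)(F)F
Why: Soft enolisation of the enone toward its only α-CH2 (C5) with silyl triflate and amine should give the cross-conjugated 2-silyloxydiene, the quaternary C4 taking the position trans to C7 (8Z by priority) to avoid allylic 1,3-strain with the vinyl group.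

Step 12
Reactants: 21 (4S)-4-benzyl-3-[(2E,8Z,10E)-9-{[tert-butyl(dimethyl)silyl]oxy}-12-{[tert-butyl(diphenyl)silyl]oxy}-3,7,7-trimethyldodeca-2,8,10-trienoyl]-1,3-oxazolidin-2-one
Product: 22 (4S)-4-benzyl-3-[6-(TBSO)-12-(TBDPSO)drim-6-en-11-oyl]-1,3-oxazolidin-2-one (trans-fused; 5α-H; 8β-CH2OTBDPS; 9β-acyl; 10β-CH3)
Conditions: Me2AlCl (1.5 equiv), CH2Cl2, −30 → 0 °C; then cold aq NaHCO3
Reagents that add atoms: none
Why: Me2AlCl should bind the imide as a cationic two-point chelate with the enoyl unit s-cis, and the electron-rich 2-silyloxydiene then adds across C9=C10 in a concerted but asynchronous [4+2] (C5–C10 leading, C8–C9 following), the tether-imposed orientation coinciding with the electronically preferred 1,4-relationship of the C6 oxygen and the C9 acyl group; the closest known reaction type is the Lewis-acid-promoted intramolecular Diels–Alder reaction of trienoyl oxazolidinone imides of the 1,7,9-decatriene class (type 1, tether on a diene terminus). Ring B is closed by the cycloaddition itself (cyclohexene from diene C5–C8 plus C9=C10) and ring A by annulation of the four-carbon tether C1–C4 as C5–C10 forms (six-membered, chair-like, the C4 gem-dimethyl group favouring the folded conformer). C10 and C9 take their relative configuration from the (E)-dienophile (C10 methyl cis to the C9 acyl group), C8 from the (E) C7=C8 bond combined with endo placement of the carbonyl (C12 cis to the acyl group), and C5 from the same endo transition state, in which the tether lies exo and 5-H ends anti to the C10 methyl (trans ring fusion). Absolute configuration follows from the benzyl group of the (S)-auxiliary, which screens one face of the chelated dienophile so that the diene adds to the C9 Si face, giving 10β-CH3 and 5α-H as in the target. The step needs endo selectivity, π-facial selectivity and survival of the enol silane: the chelate and the (E)-geometry secure the first two and the bulky, weakly basic silyl ethers the third, and because C8 later becomes trigonal and C9 is re-set by enolate oxidation only C5 and C10 must be delivered correctly.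

Step 13
Reactants: 22 (4S)-4-benzyl-3-[6-(TBSO)-12-(TBDPSO)drim-6-en-11-oyl]-1,3-oxazolidin-2-one
Product: 24 6-(TBSO)-12-(TBDPSO)drim-6-en-11-oic acid (5α-H; 8α-H; 9α-H), via peroxy acid 23 (not isolated)
Conditions: LiOH, 30% aq H2O2, THF/H2O (3:1), 0 °C; then aq Na2SO3; 0.5 M HCl to pH 4–5, 0 °C
Reagents that add atoms: hydrogen peroxide, OO
Why: Hydroperoxide should cleave the hindered imide at the exocyclic carbonyl (LiOOH hydrolysis of an N-acyloxazolidinone) and sulfite reduces the peroxy acid, giving the C11 acid and returning the auxiliary while the hindered TBS enol ether survives the brief cold treatment; epimerisation at C9 would be harmless.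

Step 14
Reactants: 24 6-(TBSO)-12-(TBDPSO)drim-6-en-11-oic acid
Product: 25 tert-butyl 6-(TBSO)-12-(TBDPSO)drim-6-en-11-oate (5α-H; 8α-H; 9α-H)
Conditions: O-tert-butyl-N,N′-diisopropylisourea, CH2Cl2, rt (crude acid used without delay)
Reagents that add atoms: O-tert-butyl-N,N′-diisopropylisourea, CC(C)N=C(OC(C)(C)C)NC(C)C
Why: tert-Butyl transfer from the isourea to the carboxylic acid (O-alkylation, insensitive to the hindered acyl carbon) should install an ester that resists lactonisation onto C12 and is later removed by acid in the presence of the trienoate.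

Step 15
Reactants: 25 tert-butyl 6-(TBSO)-12-(TBDPSO)drim-6-en-11-oate
Product: 27 tert-butyl 9α-hydroxy-6-(TBSO)-12-(TBDPSO)drim-6-en-11-oate, via potassium enolate 26 (not isolated)
Conditions: KN(SiMe3)2, THF, −78 → −40 °C; then 2-(phenylsulfonyl)-3-phenyloxaziridine, −78 °C; AcOH
Reagents that add atoms: 2-(phenylsulfonyl)-3-phenyloxaziridine, O=S(=O)(c1ccccc1)N1OC1c1ccccc1
Why: Enolate oxidation with an N-sulfonyloxaziridine should hydroxylate C9, the reagent approaching the planar enolate from the α face opposite the axial C10 methyl and the C8 β-CH2OSi group, which sets 9α-OH and 9β-CO2t-Bu; doing this before the enone exists avoids competing attack at C7 of an extended enolate.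

Step 16
Reactants: 27 tert-butyl 9α-hydroxy-6-(TBSO)-12-(TBDPSO)drim-6-en-11-oate
Product: 28 tert-butyl 9α-hydroxy-6-oxo-12-(TBDPSO)drim-7-en-11-oate
Conditions: Pd(OAc)2 (1.1 equiv), MeCN, rt → 40 °C
Reagents that add atoms: none
Why: Saegusa–Ito oxidation of the enol silane (C7-palladation from the open α face, then syn β-hydride elimination of 8α-H) should give the 7-en-6-one and erase the C8 stereocentre as planned.

Step 17
Reactants: 28 tert-butyl 9α-hydroxy-6-oxo-12-(TBDPSO)drim-7-en-11-oate
Product: 29 tert-butyl 6β,9α-dihydroxy-12-(TBDPSO)drim-7-en-11-oate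
Conditions: NaBH4, CeCl3·7H2O, MeOH, −78 → −40 °C
Reagents that add atoms: none
Why: Luche reduction gives clean 1,2-reduction, and hydride should attack C6 from the α face because the β face is screened by the syn-axial C10 and C4β methyl groups, giving the 6β (axial) allylic alcohol.

Step 18
Reactants: 29 tert-butyl 6β,9α-dihydroxy-12-(TBDPSO)drim-7-en-11-oate; 30 (2E,4E,6E)-octa-2,4,6-trienoic acid
Product: 32 tert-butyl 9α-hydroxy-6β-[(2E,4E,6E)-octa-2,4,6-trienoyloxy]-12-(TBDPSO)drim-7-en-11-oate, via mixed trichlorobenzoic anhydride 31 (not isolated)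
Conditions: 30, 2,4,6-trichlorobenzoyl chloride, Et3N, THF, rt; then 29, DMAP, toluene, rt → 45 °C
Reagents that add atoms: none
Why: Yamaguchi esterification (mixed anhydride, DMAP acyl transfer) should acylate the secondary allylic 6β-OH with retention at C6 while the tertiary 9-OH stays free.

Step 19
Reactants: 32 tert-butyl 9α-hydroxy-6β-[(2E,4E,6E)-octa-2,4,6-trienoyloxy]-12-(TBDPSO)drim-7-en-11-oate
Product: 33 tert-butyl 9α,12-dihydroxy-6β-[(2E,4E,6E)-octa-2,4,6-trienoyloxy]drim-7-en-11-oate
Conditions: HF·pyridine, pyridine, THF, 0 °C → rt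
Reagents that add atoms: none
Why: Buffered fluoride-mediated desilylation should free the primary allylic C12 alcohol without acyl migration, the bulky tert-butyl ester on quaternary C9 resisting lactonisation.

Step 20
Reactants: 33 tert-butyl 9α,12-dihydroxy-6β-[(2E,4E,6E)-octa-2,4,6-trienoyloxy]drim-7-en-11-oate
Product: 34 tert-butyl 9α-hydroxy-6β-[(2E,4E,6E)-octa-2,4,6-trienoyloxy]-12-oxodrim-7-en-11-oate
Conditions: activated MnO2 (excess), CH2Cl2, rt
Reagents that add atoms: none
Why: MnO2 oxidises allylic alcohols selectively (allylic oxidation to the enal), so C12 should reach the aldehyde level without touching the tertiary alcohol or the trienoate.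

Step 21
Reactants: 34 tert-butyl 9α-hydroxy-6β-[(2E,4E,6E)-octa-2,4,6-trienoyloxy]-12-oxodrim-7-en-11-oate
Product: 35 ustusoic acid B, 9α-hydroxy-6β-[(2E,4E,6E)-octa-2,4,6-trienoyloxy]-12-oxodrim-7-en-11-oic acid
Conditions: TFA/CH2Cl2 (1:3), 0 °C → rt
Reagents that add atoms: none
Why: Acidolysis of the tert-butyl ester with loss of isobutene should release the C11 acid; with C12 already an aldehyde no 11,12-lactone can form, and the allylic trienoate is stable because ionisation at C6 would give a formyl-destabilised cation.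

**Compound list**

1 | diethyl 2-(propan-2-ylidene)propanedioate | CCOC(=O)C(=C(C)C)C(=O)OCC | starting material
2 | allylmagnesium bromide | C=CC[Mg]Br | starting material
3 | diethyl 2-(2-methylpent-4-en-2-yl)propanedioate | CCOC(=O)C(C(=O)OCC)C(C)(C)CC=C | intermediate
4 | ethyl 3,3-dimethylhex-5-enoate | CCOC(=O)CC(C)(C)CC=C | intermediate
5 | N-methoxy-N,3,3-trimethylhex-5-enamide | CON(C)C(=O)CC(C)(C)CC=C | intermediate
6 | tert-butyl 3-oxobutanoate | CC(=O)CC(=O)OC(C)(C)C | starting material
7 | tetramethylammonium (E)-enolate of 6 | C/C([O-])=C\C(=O)OC(C)(C)C.C[N+](C)(C)C | intermediate (not isolated)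
8 | tert-butyl (2E)-3-{[(trifluoromethyl)sulfonyl]oxy}but-2-enoate | C/C(OS(=O)(=O)C(F)(F)F)=C\C(=O)OC(C)(C)C | intermediate
9 | 9-{6-[methoxy(methyl)amino]-4,4-dimethyl-6-oxohexyl}-9-borabicyclo[3.3.1]nonane | CON(C)C(=O)CC(C)(C)CCCB1C2CCCC1CCC2 | intermediate (not isolated)
10 | tert-butyl (2E)-9-[methoxy(methyl)amino]-3,7,7-trimethyl-9-oxonon-2-enoate | CON(C)C(=O)CC(C)(C)CCC/C(C)=C/C(=O)OC(C)(C)C | intermediate
11 | prop-2-yn-1-ol | C#CCO | starting material
12 | tert-butyl(diphenyl)(prop-2-yn-1-yloxy)silane | C#CCO[Si](c1ccccc1)(c1ccccc1)C(C)(C)C | intermediate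
13 | chlorobis(cyclopentadienyl)[(1E)-3-{[tert-butyl(diphenyl)silyl]oxy}prop-1-en-1-yl]zirconium | Cl[Zr](/C=C/CO[Si](c1ccccc1)(c1ccccc1)C(C)(C)C)(C1C=CC=C1)C1C=CC=C1 | intermediate (not isolated)
14 | tert-butyl{[(2E)-3-iodoprop-2-en-1-yl]oxy}diphenylsilane | I/C=C/CO[Si](c1ccccc1)(c1ccccc1)C(C)(C)C | intermediate
15 | [(1E)-3-{[tert-butyl(diphenyl)silyl]oxy}prop-1-en-1-yl]lithium | [Li]/C=C/CO[Si](c1ccccc1)(c1ccccc1)C(C)(C)C | intermediate (not isolated)
16 | tert-butyl (2E,10E)-12-{[tert-butyl(diphenyl)silyl]oxy}-3,7,7-trimethyl-9-oxododeca-2,10-dienoate | CC(C)(C)OC(=O)/C=C(\C)CCCC(C)(C)CC(=O)/C=C/CO[Si](c1ccccc1)(c1ccccc1)C(C)(C)C | intermediate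
17 | (2E,10E)-12-{[tert-butyl(diphenyl)silyl]oxy}-3,7,7-trimethyl-9-oxododeca-2,10-dienoic acid | OC(=O)/C=C(\C)CCCC(C)(C)CC(=O)/C=C/CO[Si](c1ccccc1)(c1ccccc1)C(C)(C)C | intermediate
18 | (4S)-4-benzyl-1,3-oxazolidin-2-one | O=C1N[C@@H](Cc2ccccc2)CO1 | starting material
19 | mixed anhydride of 17 with pivalic acid | CC(C)(C)C(=O)OC(=O)/C=C(\C)CCCC(C)(C)CC(=O)/C=C/CO[Si](c1ccccc1)(c1ccccc1)C(C)(C)C | intermediate (not isolated)
20 | (4S)-4-benzyl-3-[(2E,10E)-12-{[tert-butyl(diphenyl)silyl]oxy}-3,7,7-trimethyl-9-oxododeca-2,10-dienoyl]-1,3-oxazolidin-2-one | O=C(/C=C(\C)CCCC(C)(C)CC(=O)/C=C/CO[Si](c1ccccc1)(c1ccccc1)C(C)(C)C)N1[C@@H](Cc2ccccc2)COC1=O | intermediate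
21 | (4S)-4-benzyl-3-[(2E,8Z,10E)-9-{[tert-butyl(dimethyl)silyl]oxy}-12-{[tert-butyl(diphenyl)silyl]oxy}-3,7,7-trimethyldodeca-2,8,10-trienoyl]-1,3-oxazolidin-2-one (key-step precursor) | O=C(/C=C(\C)CCCC(C)(C)/C=C(O[Si](C)(C)C(C)(C)C)/C=C/CO[Si](c1ccccc1)(c1ccccc1)C(C)(C)C)N1[C@@H](Cc2ccccc2)COC1=O | intermediate
22 | (4S)-4-benzyl-3-[6-(TBSO)-12-(TBDPSO)drim-6-en-11-oyl]-1,3-oxazolidin-2-one; trans-fused, 5α-H, 8β-CH2OTBDPS, 9β-acyl, 10β-CH3 (key-step product) | CC(C)(C)[Si](C)(C)OC1=C[C@H](CO[Si](c3ccccc3)(c4ccccc4)C(C)(C)C)[C@H](C(=O)N5[C@@H](Cc6ccccc6)COC5=O)[C@@]2(C)CCCC(C)(C)[C@H]12 | intermediate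
23 | 6-(TBSO)-12-(TBDPSO)drim-6-ene-11-peroxoic acid (lithium salt in the flask) | CC(C)(C)[Si](C)(C)OC1=C[C@H](CO[Si](c3ccccc3)(c4ccccc4)C(C)(C)C)[C@H](C(=O)OO)[C@@]2(C)CCCC(C)(C)[C@H]12 | intermediate (not isolated)
24 | 6-(TBSO)-12-(TBDPSO)drim-6-en-11-oic acid; 5α-H, 8α-H, 9α-H | CC(C)(C)[Si](C)(C)OC1=C[C@H](CO[Si](c3ccccc3)(c4ccccc4)C(C)(C)C)[C@H](C(=O)O)[C@@]2(C)CCCC(C)(C)[C@H]12 | intermediate
25 | tert-butyl 6-(TBSO)-12-(TBDPSO)drim-6-en-11-oate; 5α-H, 8α-H, 9α-H | CC(C)(C)[Si](C)(C)OC1=C[C@H](CO[Si](c3ccccc3)(c4ccccc4)C(C)(C)C)[C@H](C(=O)OC(C)(C)C)[C@@]2(C)CCCC(C)(C)[C@H]12 | intermediate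
26 | potassium C9 ester enolate of 25 | CC(C)(C)[Si](C)(C)OC1=C[C@H](CO[Si](c3ccccc3)(c4ccccc4)C(C)(C)C)C(=C([O-])OC(C)(C)C)[C@@]2(C)CCCC(C)(C)[C@H]12.[K+] | intermediate (not isolated)
27 | tert-butyl 9α-hydroxy-6-(TBSO)-12-(TBDPSO)drim-6-en-11-oate | CC(C)(C)[Si](C)(C)OC1=C[C@H](CO[Si](c3ccccc3)(c4ccccc4)C(C)(C)C)[C@](O)(C(=O)OC(C)(C)C)[C@@]2(C)CCCC(C)(C)[C@H]12 | intermediate
28 | tert-butyl 9α-hydroxy-6-oxo-12-(TBDPSO)drim-7-en-11-oate | O=C1C=C(CO[Si](c3ccccc3)(c4ccccc4)C(C)(C)C)[C@](O)(C(=O)OC(C)(C)C)[C@@]2(C)CCCC(C)(C)[C@H]12 | intermediate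
29 | tert-butyl 6β,9α-dihydroxy-12-(TBDPSO)drim-7-en-11-oate | O[C@@H]1C=C(CO[Si](c3ccccc3)(c4ccccc4)C(C)(C)C)[C@](O)(C(=O)OC(C)(C)C)[C@@]2(C)CCCC(C)(C)[C@H]12 | intermediate
30 | (2E,4E,6E)-octa-2,4,6-trienoic acid | C/C=C/C=C/C=C/C(=O)O | starting material
31 | (2E,4E,6E)-octa-2,4,6-trienoic 2,4,6-trichlorobenzoic anhydride | C/C=C/C=C/C=C/C(=O)OC(=O)c1c(Cl)cc(Cl)cc1Cl | intermediate (not isolated)
32 | tert-butyl 9α-hydroxy-6β-[(2E,4E,6E)-octa-2,4,6-trienoyloxy]-12-(TBDPSO)drim-7-en-11-oate | C/C=C/C=C/C=C/C(=O)O[C@@H]1C=C(CO[Si](c3ccccc3)(c4ccccc4)C(C)(C)C)[C@](O)(C(=O)OC(C)(C)C)[C@@]2(C)CCCC(C)(C)[C@H]12 | intermediate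
33 | tert-butyl 9α,12-dihydroxy-6β-[(2E,4E,6E)-octa-2,4,6-trienoyloxy]drim-7-en-11-oate | C/C=C/C=C/C=C/C(=O)O[C@@H]1C=C(CO)[C@](O)(C(=O)OC(C)(C)C)[C@@]2(C)CCCC(C)(C)[C@H]12 | intermediate
34 | tert-butyl 9α-hydroxy-6β-[(2E,4E,6E)-octa-2,4,6-trienoyloxy]-12-oxodrim-7-en-11-oate | C/C=C/C=C/C=C/C(=O)O[C@@H]1C=C(C=O)[C@](O)(C(=O)OC(C)(C)C)[C@@]2(C)CCCC(C)(C)[C@H]12 | intermediate
35 | ustusoic acid B | C/C=C/C=C/C=C/C(=O)O[C@@H]1C=C(C=O)[C@](O)(C(=O)O)[C@@]2(C)CCCC(C)(C)[C@H]12 | target

**Step count and risks**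

Total step count: 21. Longest linear sequence: 18 steps (steps 1, 2, 3, 5 and 8 to 21).

Most likely to fail, step 12: the cycloaddition may be too slow at the β,β-disubstituted dienophile that must create quaternary C10, so that Lewis-acid-induced loss of the enol silane or a stalled Mukaiyama–Michael addition competes, and endo or facial selectivity may erode. The fallback replaces the Lewis-acid cycloaddition by a stepwise anionic Michael–Michael annulation and sets out from enone imide 20. LiN(SiMe3)2 in THF at −78 °C should give the cross-conjugated lithium dienolate F1, whose C5 adds to C10 of the lithium-chelated enoyl imide; the imide enolate so formed closes C9–C8 onto the enone, and cold dilute HCl then gives the bicyclic 6-oxo imide F2. Soft enolisation toward C7 (TBSOTf, Et3N; C5 is a hindered methine) returns to the route at 22. Since C8 later becomes trigonal and C9 is re-set, only the C5/C10 relationship has to match.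

Second, step 15: enolisation of the hindered C9 methine beside quaternary C10 may be incomplete, or the tetrasubstituted enolate may react so sluggishly that the sulfonimine by-product intercepts it. The fallback changes the oxidation mode to aerobic γ-oxidation of a vinylogous β-keto ester and sets out from 25. Saegusa–Ito oxidation (Pd(OAc)2, MeCN) should give tert-butyl 6-oxo-12-(TBDPSO)drim-7-en-11-oate F3, whose doubly activated C9–H is removed by KOt-Bu in THF/t-BuOH under O2 in the presence of P(OEt)3. Oxygen should add to C9 from the α face, the 9α-hydroperoxide F4 is reduced in situ by the phosphite, and the sequence rejoins the route at 28.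

Third, step 18: acyl transfer to the axial 6β-hydroxyl, which is 1,3-diaxial to two methyl groups, may be slow, and long exposure of the trienoyl donor to DMAP invites isomerisation or oligomerisation of the polyene. The fallback builds the trienoate on the alcohol instead of transferring it and sets out from 29. Esterification with the small diethylphosphonoacetic acid (DCC, DMAP, CH2Cl2) should give tert-butyl 6β-[(diethoxyphosphoryl)acetoxy]-9α-hydroxy-12-(TBDPSO)drim-7-en-11-oate F5. Horner–Wadsworth–Emmons olefination with (2E,4E)-hexa-2,4-dienal (LiCl, DBU, MeCN) then forms the 2E double bond and returns to the route at 32.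

**Further compounds**

F1 | step 12 | lithium cross-conjugated dienolate of 20 | O=C(/C=C(\C)CCCC(C)(C)/C=C([O-])/C=C/CO[Si](c1ccccc1)(c1ccccc1)C(C)(C)C)N1[C@@H](Cc2ccccc2)COC1=O.[Li+]
F2 | step 12 | (4S)-4-benzyl-3-[6-oxo-12-(TBDPSO)driman-11-oyl]-1,3-oxazolidin-2-one (5α-H, 8α-H, 9α-H) | O=C1C[C@H](CO[Si](c3ccccc3)(c4ccccc4)C(C)(C)C)[C@H](C(=O)N5[C@@H](Cc6ccccc6)COC5=O)[C@@]2(C)CCCC(C)(C)[C@H]12
F3 | step 15 | tert-butyl 6-oxo-12-(TBDPSO)drim-7-en-11-oate (9α-H) | O=C1C=C(CO[Si](c3ccccc3)(c4ccccc4)C(C)(C)C)[C@H](C(=O)OC(C)(C)C)[C@@]2(C)CCCC(C)(C)[C@H]12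
F4 | step 15 | tert-butyl 9α-hydroperoxy-6-oxo-12-(TBDPSO)drim-7-en-11-oate | O=C1C=C(CO[Si](c3ccccc3)(c4ccccc4)C(C)(C)C)[C@](OO)(C(=O)OC(C)(C)C)[C@@]2(C)CCCC(C)(C)[C@H]12
F5 | step 18 | tert-butyl 6β-[(diethoxyphosphoryl)acetoxy]-9α-hydroxy-12-(TBDPSO)drim-7-en-11-oate | CCOP(=O)(OCC)CC(=O)O[C@@H]1C=C(CO[Si](c3ccccc3)(c4ccccc4)C(C)(C)C)[C@](O)(C(=O)OC(C)(C)C)[C@@]2(C)CCCC(C)(C)[C@H]12
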